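Ring carbons are numbered C1–C13 as they appear in the target SMILES (C1 octyl-bearing; ring A cyclobutane C1/C2/C12/C11; ring B cyclohexene C2–C5/C13/C12; ring C cyclopentane C9–C13; ring D C5–C9/C13). Bond C2–C12, common to rings A and B, is the ring-fusion bond of a bicyclo[4.2.0]octadiene and is made by 6π-electrocyclisation of a monocyclic eight-membered trienyl silyl ether that carries trans octyl and dienoate arms. The closure is reversible; only the isomer with the dienoate arm syn to ring B is drained by an intramolecular Diels–Alder reaction onto the C5=C13 enol ether. One operation thus forms four rings and six stereocentres with the C5 oxygen in place.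

Key step: step 7

Remark on the chemistry: the sense of asymmetric induction in step 2 is assumed; if the (1S,4S) alcohol should form, the enantiomeric ligand is used. Locants C1–C13 in steps 7–10 are those defined above; the monocyclic compounds carry their own ring locants.

Step 1
Reactants: 1 cyclooctatetraene
Product: 2 cyclooctatetraene monoepoxide (meso (1R,8S)-9-oxabicyclo[6.1.0]nona-2,4,6-triene)
Conditions: mCPBA (0.7 equiv), NaHCO3, CH2Cl2, 0 °C → rt
Reagents that add atoms: 3-chloroperoxybenzoic acid (mCPBA), OOC(=O)c1cccc(Cl)c1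
Why: Prilezhaev epoxidation of one of the four equivalent cis double bonds, with substoichiometric peracid to limit double oxidation, should give the meso cis-epoxide, so no stereocentre needs control yet.

Step 2
Reactants: 2 cyclooctatetraene monoepoxide; 3 (1,3-dioxolan-2-ylmethyl)magnesium bromide
Product: 5 (1R,4R)-4-(1,3-dioxolan-2-ylmethyl)cycloocta-2,5,7-trien-1-ol (OH and side chain trans), via diorganozinc 4 (not isolated)
Conditions: ZnCl2 (0.5 equiv per 3), THF, 0 °C, 1,4-dioxane, filtration; Cu(OTf)2 (3 mol %), (R,S,S)-BINOL N,N-bis(1-phenylethyl)phosphoramidite (6 mol %), toluene, −78 → −10 °C; aq NH4Cl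
Reagents that add atoms: none
Why: Copper-catalysed enantioselective anti-SN2' ring opening of a meso vinyl epoxide by a dialkylzinc (desymmetrisation), in which the chiral copper–phosphoramidite complex should differentiate the two enantiotopic allylic termini and deliver the alkyl group anti to the departing oxygen, setting the ring stereocentre that becomes C11 and the trans carbinol.

Step 3
Reactants: 5 (1R,4R)-trienol
Product: 6 (4R)-4-(1,3-dioxolan-2-ylmethyl)cycloocta-2,5,7-trien-1-one
Conditions: Dess–Martin periodinane, NaHCO3, CH2Cl2, 0 °C; used at once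
Reagents that add atoms: none
Why: Dess–Martin oxidation under buffered, non-enolising conditions should give the cross-conjugated trienone without touching the doubly allylic stereocentre, whose γ-proton would be lost under acid or base.

Step 4
Reactants: 6 (4R)-trienone; 7 n-octylmagnesium bromide
Product: 9 (4S,5S)-4-(1,3-dioxolan-2-ylmethyl)-5-octylcycloocta-2,6-dien-1-one (substituents trans), via bromomagnesium trienolate 8 (not isolated)
Conditions: 7 (2.2 equiv), CuBr·SMe2 (1.1 equiv), THF, −78 °C; then 6, −78 → −40 °C; aq NH4Cl, −78 °C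
Reagents that add atoms: none
Why: Conjugate 1,6-addition of a dialkylcuprate to the dienone arm (attack at the δ-carbon, the terminus of the longer conjugated system) should occur anti to the neighbouring substituent on the tub-shaped ring and set the octyl-bearing centre (future C1) trans to it, and kinetic α-protonation of the trienolate gives the 2,6-dienone (a conjugated 2,7-dienone isomer, if formed, converges in step 7).

Step 5
Reactants: 9 (4S,5S)-dienone acetal
Product: 10 2-[(1S,8S)-8-octyl-4-oxocycloocta-2,6-dien-1-yl]acetaldehyde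
Conditions: p-TsOH·H2O (10 mol %), acetone/H2O 10:1, rt
Reagents that add atoms: water, O
Why: Acid-catalysed transacetalisation of the dioxolane in wet acetone should unmask the aldehyde under conditions too mild to enolise the ketone toward the ring stereocentres.

Step 6
Reactants: 10 keto aldehyde; 11 triethyl 4-phosphonocrotonate (ethyl (2E)-4-(diethoxyphosphoryl)but-2-enoate)
Product: 12 ethyl (2E,4E)-6-[(1S,8S)-8-octyl-4-oxocycloocta-2,6-dien-1-yl]hexa-2,4-dienoate
Conditions: 11 (1.3 equiv), LiN(SiMe3)2 (1.2 equiv), THF, −78 °C; then 10, −78 → 0 °C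
Reagents that add atoms: none
Why: Vinylogous Horner–Wadsworth–Emmons olefination with a preformed, weakly basic phosphonate anion should be chemoselective for the aldehyde over the ketone and E-selective, the crotonate unit entering as the (2E,4E)-dienoate.

Step 7
Reactants: 12 keto dienoate
Product: 15 tetracyclic silyl ether ester (rings A to D closed; C5–OSiEt3; C6–H with CO2Et cis to C10; C7=C8), via silyl trienol ether 13 (not isolated), via bicyclo[4.2.0]octadiene 14 (not isolated)
Conditions: Et3SiOTf (1.3 equiv), Et3N (2.5 equiv), CH2Cl2, −78 → 0 °C; filtration through basic Al2O3 (pentane); toluene (0.005 M), BHT (cat.), 110 °C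
Reagents that add atoms: triethylsilyl trifluoromethanesulfonate, CC[Si](CC)(CC)OS(=O)(=O)C(F)(F)F
Why: Soft enolisation of 12 at the doubly activated C4 methylene gives silyl trienol ether 13, whose thermal disrotatory 6π-electrocyclisation forms C2–C12 and so closes ring A (four-membered) and ring B (six-membered) together as a cis-fused bicyclo[4.2.0]octa-2,4-diene, after which an intramolecular Diels–Alder reaction of the dienoate (diene C9=C8–C7=C6) with the C13=C5 silyl enol ether closes ring C (five-membered tether ring, bond C9–C13) and ring D (six-membered cycloadduct ring, bond C5–C6). The closest known reaction type is the thermal 6π-electrocyclisation/intramolecular [4+2] cascade of 7,8-trans-disubstituted cycloocta-1,3,5-trienes, run here with inverse electron demand so that the nucleophilic enol ether carbon C13 meets the electrophilic δ-carbon C9. C2 and C12 are set cis by disrotation, and the two disrotatory senses give two bicyclic diastereomers that interconvert through 13, so the whole population should drain through 14, the only isomer whose dienoate arm on C11 lies over ring B. C13, C9, C5 and C6 arise from suprafacial addition to the one reachable face of ring B (the face carrying ring A): the C5 oxygen ends cis to C13–H, the one-carbon tether forces the (E,E)-diene to approach with its chain pointing away from ring B so that ring C is trans-fused to ring D, and the ester ends cis to C10. The step needs enolisation toward C4 and not γ-deprotonation at C11 (C4–H is both α-keto and allylic), and the fused rather than the bridged mode of cycloaddition (ring silyloxydiene adding to C8=C9), which the outward orientation of the arm and the pairing of C6 with the oxocarbenium-like C5 should secure. The absolute sense is dictated by C1 and C11 from steps 2 and 4, and high dilution suppresses intermolecular pairing.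

Step 8
Reactants: 15 tetracyclic silyl ether ester
Product: 17 C6-phenylselanyl derivative of 15 (Se cis to C10), via lithium ester enolate 16 (not isolated)
Conditions: LiN(iPr)2 (1.5 equiv), THF, −78 °C; PhSeBr (1.6 equiv), −78 °C
Reagents that add atoms: phenylselenenyl bromide, Br[Se]c1ccccc1
Why: α-Selenenylation of the ester enolate, in which the electrophile should enter C6 anti to the axial C4 branch on the neighbouring quaternary C5, that is on the face of C10, and the resulting selenide has no eliminable β-hydrogen.

Step 9
Reactants: 17 selenide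
Product: 20 ethyl ester C5-triethylsilyl ether of the target (C6=C7; C8–OH cis to C10), via allylic selenoxide 18 (not isolated), via selenenate ester 19 (not isolated)
Conditions: 30 % H2O2 (3 equiv), pyridine (3 equiv), CH2Cl2, 0 °C → rt
Reagents that add atoms: hydrogen peroxide, OO
Why: Oxidation to the allylic selenoxide should trigger a suprafacial 2,3-sigmatropic shift (the selenoxide analogue of the Mislow–Evans rearrangement) that moves the alkene into conjugation (C6=C7) and delivers oxygen to C8 on the face that carried selenium, cis to C10 and to the C5 oxygen, the selenenate ester being hydrolysed in situ.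

Step 10
Reactants: 20 hydroxy enoate silyl ether
Product: 22 target acid CNP0106718.3, via diol ethyl ester 21 (not isolated)
Conditions: Bu4NF (1.5 equiv), THF, 0 °C → rt; then LiOH·H2O (5 equiv), THF/MeOH/H2O, rt; 1 M HCl to pH 3, 0 °C
Reagents that add atoms: lithium hydroxide, [Li+].[OH-]
Why: Fluoride should cleave the tertiary triethylsilyl ether and hydroxide saponify the ethyl ester without touching any stereocentre, and since the carboxyl group and C8–OH lie trans across the ring alkene no lactone can form.

Compound list
1 | cyclooctatetraene | C1=CC=CC=CC=C1 | starting material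
2 | cyclooctatetraene monoepoxide, meso (1R,8S)-9-oxabicyclo[6.1.0]nona-2,4,6-triene | C1=CC=C[C@H]2O[C@H]2C=C1 | intermediate
3 | (1,3-dioxolan-2-ylmethyl)magnesium bromide | Br[Mg]CC1OCCO1 | starting material
4 | bis(1,3-dioxolan-2-ylmethyl)zinc | C(C1OCCO1)[Zn]CC1OCCO1 | intermediate
5 | (1R,4R)-4-(1,3-dioxolan-2-ylmethyl)cycloocta-2,5,7-trien-1-ol (trans) | O1CCOC1C[C@H]2C=C[C@H](O)C=CC=C2 | intermediate
6 | (4R)-4-(1,3-dioxolan-2-ylmethyl)cycloocta-2,5,7-trien-1-one | O1CCOC1C[C@H]2C=CC(=O)C=CC=C2 | intermediate
7 | n-octylmagnesium bromide | CCCCCCCC[Mg]Br | starting material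
8 | bromomagnesium trienolate from 1,6-addition (oxygen on the central carbon of the ring triene; octyl and side chain trans) | CCCCCCCC[C@H]1C=CC=C(O[Mg]Br)C=C[C@@H]1CC2OCCO2 | intermediate
9 | (4S,5S)-4-(1,3-dioxolan-2-ylmethyl)-5-octylcycloocta-2,6-dien-1-one (trans) | CCCCCCCC[C@H]1C=CCC(=O)C=C[C@@H]1CC2OCCO2 | intermediate
10 | 2-[(1S,8S)-8-octyl-4-oxocycloocta-2,6-dien-1-yl]acetaldehyde | CCCCCCCC[C@H]1C=CCC(=O)C=C[C@@H]1CC=O | intermediate
11 | triethyl 4-phosphonocrotonate, ethyl (2E)-4-(diethoxyphosphoryl)but-2-enoate | CCOC(=O)/C=C/CP(=O)(OCC)OCC | starting material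
12 | ethyl (2E,4E)-6-[(1S,8S)-8-octyl-4-oxocycloocta-2,6-dien-1-yl]hexa-2,4-dienoate | CCCCCCCC[C@H]1C=CCC(=O)C=C[C@@H]1C/C=C/C=C/C(=O)OCC | intermediate
13 | ethyl (2E,4E)-6-[(1S,8S)-8-octyl-4-(triethylsilyloxy)cycloocta-2,4,6-trien-1-yl]hexa-2,4-dienoate | CCCCCCCC[C@H]1C=CC=C(O[Si](CC)(CC)CC)C=C[C@@H]1C/C=C/C=C/C(=O)OCC | intermediate
14 | bicyclo[4.2.0]octa-2,4-diene valence isomer of 13 (cis-fused; C5–OSiEt3; octyl on C1 anti and dienoate arm on C11 syn to ring B) | CCCCCCCC[C@H]1[C@@H]2C=CC(O[Si](CC)(CC)CC)=C[C@@H]2[C@@H]1C/C=C/C=C/C(=O)OCC | intermediate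
15 | tetracyclic silyl ether ester (target skeleton; C5–OSiEt3 cis to C13–H; C6–H with CO2Et cis to C10; C7=C8; ring C trans-fused to ring D) | CCCCCCCC[C@H]1[C@@H]2C=C[C@]3(O[Si](CC)(CC)CC)[C@@H](C(=O)OCC)C=C[C@H]4C[C@H]1[C@H]2[C@@H]43 | intermediate
16 | lithium ester enolate of 15 | CCCCCCCC[C@H]1[C@@H]2C=C[C@]3(O[Si](CC)(CC)CC)C(=C(OCC)O[Li])C=C[C@H]4C[C@H]1[C@H]2[C@@H]43 | intermediate
17 | C6-phenylselanyl derivative of 15 (Se cis to C10) | CCCCCCCC[C@H]1[C@@H]2C=C[C@]3(O[Si](CC)(CC)CC)[C@@](C(=O)OCC)([Se]c5ccccc5)C=C[C@H]4C[C@H]1[C@H]2[C@@H]43 | intermediate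
18 | allylic selenoxide of 17 | CCCCCCCC[C@H]1[C@@H]2C=C[C@]3(O[Si](CC)(CC)CC)[C@@](C(=O)OCC)([Se](=O)c5ccccc5)C=C[C@H]4C[C@H]1[C@H]2[C@@H]43 | intermediate
19 | C8 phenylselenenate ester (C6=C7 enoate; C8–O cis to C10) | CCCCCCCC[C@H]1[C@@H]2C=C[C@]3(O[Si](CC)(CC)CC)C(C(=O)OCC)=C[C@@H](O[Se]c5ccccc5)[C@H]4C[C@H]1[C@H]2[C@@H]43 | intermediate
20 | ethyl ester C5-triethylsilyl ether of the target | CCCCCCCC[C@H]1[C@@H]2C=C[C@]3(O[Si](CC)(CC)CC)C(C(=O)OCC)=C[C@@H](O)[C@H]4C[C@H]1[C@H]2[C@@H]43 | intermediate
21 | ethyl ester of the target (C5 and C8 diol) | CCCCCCCC[C@H]1[C@@H]2C=C[C@]3(O)C(C(=O)OCC)=C[C@@H](O)[C@H]4C[C@H]1[C@H]2[C@@H]43 | intermediate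
22 | CNP0106718.3 (rings A/B, B/C and B/D cis-fused, C/D trans-fused; octyl anti to ring B; C5–OH and C8–OH cis to each other, to C13–H and to C10) | CCCCCCCC[C@H]1[C@@H]2C=C[C@]3(O)C(C(=O)O)=C[C@@H](O)[C@H]4C[C@H]1[C@H]2[C@@H]43 | target

Total step count: 10. Longest linear sequence: 10 steps (from cyclooctatetraene 1).

Steps most likely to fail

Step 7. The cycloaddition has to build the fully substituted C5 on a trisubstituted silyloxy alkene. It may be outrun by 1,5-hydrogen shifts of the triene, or diverted into the bridged mode in which the electron-rich ring diene adds to the C8=C9 bond. The fallback takes the oxygen off the ring before the cascade and restores it afterwards; it sets out from 12 and comes back to the route at 21. Ketone 12 is converted with KN(SiMe3)2 and PhNTf2 into the trienyl triflate F1. F1 is reduced with Pd(OAc)2, PPh3, Bu3N and HCO2H to the parent trans-disubstituted cyclooctatriene F2. Heating F2 in toluene should run the same electrocyclisation/cycloaddition on an unhindered, unpolarised ring diene and give the C5–H tetracycle F3. Selenenylation as in step 8 gives the selenide F4, and oxidation as in step 9 gives the hydroxy enoate F5. SeO2 with tBuOOH then hydroxylates the doubly allylic C5–H with retention (ene reaction followed by a 2,3-shift) to give 21, which is saponified with LiOH as in step 10.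

Step 4. The cuprate may add in a 1,4 sense to the shorter enone arm or to the β-carbon of the dienone arm, or approach the face syn to the neighbouring substituent. The fallback replaces the organometallic nucleophile by a radical chain; it sets out from 6 and comes back at 9. Tri-n-octylborane (from 1-octene and BH3·SMe2) with a trace of O2 in THF/H2O generates octyl radicals. These should add to the far terminus of the dienone, the position that gives the most delocalised radical, anti to the neighbouring substituent. The chain is carried by the dioctylboron trienolate F6, which is hydrolysed in the same flask to 9.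

Step 8. Deprotonation next to the quaternary C5 may be slow, the enolate may expel the silyloxy group, or the electrophile may enter on the wrong face. The fallback oxidises the alkene first and needs only a mild base; it sets out from 15 and comes back at 22. Dimethyldioxirane should epoxidise C7=C8 on the face away from the pseudoaxial ester to give the epoxy ester F7. DBU opens the epoxide by E1cB elimination to the C8-epimeric allylic alcohol F8. Mitsunobu inversion with 4-nitrobenzoic acid, PPh3 and diisopropyl azodicarboxylate gives the 4-nitrobenzoate F9 with the required C8 configuration. The conditions of step 10 then cleave the silyl ether and both esters to give 22. Should the epoxidation take the other face, the ring opening would give 20 directly.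

Further compounds
F1 | step 7 | ethyl (2E,4E)-6-[(1S,8S)-8-octyl-4-(trifluoromethylsulfonyloxy)cycloocta-2,4,6-trien-1-yl]hexa-2,4-dienoate | CCCCCCCC[C@H]1C=CC=C(OS(=O)(=O)C(F)(F)F)C=C[C@@H]1C/C=C/C=C/C(=O)OCC
F2 | step 7 | ethyl (2E,4E)-6-(trans-8-octylcycloocta-2,4,6-trien-1-yl)hexa-2,4-dienoate (ring stereocentres as in 13) | CCCCCCCC[C@H]1C=CC=CC=C[C@@H]1C/C=C/C=C/C(=O)OCC
F3 | step 7 | C5–H tetracyclic ester (as 15 without the silyloxy group; C5–H cis to C13–H) | CCCCCCCC[C@H]1[C@@H]2C=C[C@@H]3[C@@H](C(=O)OCC)C=C[C@H]4C[C@H]1[C@H]2[C@@H]43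
F4 | step 7 | C6-phenylselanyl derivative of F3 (Se cis to C10) | CCCCCCCC[C@H]1[C@@H]2C=C[C@@H]3[C@@](C(=O)OCC)([Se]c5ccccc5)C=C[C@H]4C[C@H]1[C@H]2[C@@H]43
F5 | step 7 | C5–H hydroxy enoate (C6=C7; C8–OH cis to C10) | CCCCCCCC[C@H]1[C@@H]2C=C[C@@H]3C(C(=O)OCC)=C[C@@H](O)[C@H]4C[C@H]1[C@H]2[C@@H]43
F6 | step 4 | dioctylboron trienolate corresponding to 8 | CCCCCCCC[C@H]1C=CC=C(OB(CCCCCCCC)CCCCCCCC)C=C[C@@H]1CC2OCCO2
F7 | step 8 | C7,C8-epoxide of 15 (oxygen anti to the ester and to C10) | CCCCCCCC[C@H]1[C@@H]2C=C[C@]3(O[Si](CC)(CC)CC)[C@@H](C(=O)OCC)[C@@H]5O[C@@H]5[C@H]4C[C@H]1[C@H]2[C@@H]43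
F8 | step 8 | C8 epimer of 20 (C8–OH trans to C10) | CCCCCCCC[C@H]1[C@@H]2C=C[C@]3(O[Si](CC)(CC)CC)C(C(=O)OCC)=C[C@H](O)[C@H]4C[C@H]1[C@H]2[C@@H]43
F9 | step 8 | C8 4-nitrobenzoate of 20 (C8–O cis to C10) | CCCCCCCC[C@H]1[C@@H]2C=C[C@]3(O[Si](CC)(CC)CC)C(C(=O)OCC)=C[C@@H](OC(=O)c5ccc(cc5)[N+](=O)[O-])[C@H]4C[C@H]1[C@H]2[C@@H]43
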